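## Retrosynthetic overview

1. Target 26 ⇐ methyl ester 25 ⇐ acylphloroglucinol 23, by Pd-catalysed enantioselective dearomative prenylation at C6 of the chromene (last C–C bond, sets the quaternary centre).
2. Cyclobutane (C1 carries the CH2 link, C2 the isopropenyl group, C3 the two methyl groups, C4 is CH2): bond C2–C3 is closed after every other ring. Ring carbon C3 with its gem-dimethyl pair is a tertiary carbocation in disguise, and the adjacent C2–H bearing C(CH3)=CH2 is the footprint of γ-attack by an allylsilane. An acyclic tertiary chloride/allylsilane (20) therefore closes in one SE2′ event, and the catalytically set C1 centre relays to C2.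
3. Side chain, built on the aromatic core: O-allylation/Claisen to C6, cross-metathesis to an allylic carbonate, Pd allyl–allyl coupling with methallyl-B(pin) (sets C1), HCl addition, cross-metathesis with methallylsilane.
4. Core 9: Pechmann coumarin from phloroglucinol, selective O-7 methylation, CuH conjugate reduction (sets the hexanoate centre), Friedel–Crafts/oxa-Michael pyranone annulation, BCl3 demethylation. The lactone masks the acid and one phenol until step 14.
5. Ring order: benzene ring (bought) → lactone (temporary, step 1) → pyranone (step 4) → cyclobutane (step 13).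

Key step: step 13

Assumption: in the ligand-controlled steps 3 and 10 the ligand enantiomer named is taken to give the configuration drawn; if the sense of induction on these substrates is the opposite, its antipode is used. Step 15 is written for whichever ligand enantiomer gives the configuration drawn.

## Route

Step 1
Reactants: 1 phloroglucinol; 2 ethyl 3-oxohexanoate
Product: 3 5,7-dihydroxy-4-propyl-2H-chromen-2-one
Conditions: conc. H2SO4, 0 °C to rt
Reagents that add atoms: none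
Why: Pechmann condensation, in which acid-catalysed transesterification, ring hydroxyalkylation of the symmetrical phloroglucinol and dehydration should give the 4-propylcoumarin as the only regioisomer.

Step 2
Reactants: 3 5,7-dihydroxy-4-propyl-2H-chromen-2-one
Product: 4 5-hydroxy-7-methoxy-4-propyl-2H-chromen-2-one
Conditions: MeI (1.05 equiv), K2CO3, acetone, rt
Reagents that add atoms: iodomethane, CI
Why: Williamson etherification, in which the 7-OH (conjugated with the pyranone carbonyl and unhindered) is more acidic and more accessible than the 5-OH peri to the propyl group, so one equivalent of MeI should methylate O-7 selectively.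

Step 3
Reactants: 4 5-hydroxy-7-methoxy-4-propyl-2H-chromen-2-one
Product: 5 (4R)-5-hydroxy-7-methoxy-4-propyl-3,4-dihydro-2H-chromen-2-one
Conditions: Cu(OAc)2 (5 mol %), (S)-DTBM-SEGPHOS, (EtO)2MeSiH (excess), t-BuOH, THF, 0 °C to rt; aq. NH4Cl
Reagents that add atoms: none
Why: CuH-catalysed asymmetric conjugate reduction of a 4-substituted coumarin (Buchwald type), in which the ligand-bound copper hydride should add to one face of C4 and set the 4R centre while the lactone carbonyl is spared.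

Step 4
Reactants: 5 (4R)-5-hydroxy-7-methoxy-4-propyl-3,4-dihydro-2H-chromen-2-one; 6 3-methylbut-2-enoic acid
Product: 8 (10R)-5-methoxy-2,2-dimethyl-10-propyl-2,3,9,10-tetrahydro-4H,8H-pyrano[2,3-f]chromene-4,8-dione, via ortho-acyl phenol enone 7 (not isolated)
Conditions: P2O5/MeSO3H (Eaton's reagent), 70 °C
Reagents that add atoms: none
Why: Friedel–Crafts acylation/oxa-Michael chromanone annulation, in which acylation ortho to the only free phenol (through the aryl ester and Fries shift) gives enone 7, which can close only onto O-5 because O-7 is methylated, so the pyranone should form with the required regiochemistry.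

Step 5
Reactants: 8 (10R)-5-methoxy-2,2-dimethyl-10-propyl-2,3,9,10-tetrahydro-4H,8H-pyrano[2,3-f]chromene-4,8-dione
Product: 9 (10R)-5-hydroxy-2,2-dimethyl-10-propyl-2,3,9,10-tetrahydro-4H,8H-pyrano[2,3-f]chromene-4,8-dione
Conditions: BCl3, CH2Cl2, −78 to 0 °C; aq. work-up
Reagents that add atoms: none
Why: chelation-assisted aryl methyl ether cleavage, in which BCl3 bound to the pyranone carbonyl should remove only the peri methyl group and leave the tertiary alkyl aryl ether and the lactone intact.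

Step 6
Reactants: 9 (10R)-5-hydroxy-2,2-dimethyl-10-propyl-2,3,9,10-tetrahydro-4H,8H-pyrano[2,3-f]chromene-4,8-dione; 10 allyl bromide
Product: 11 (10R)-2,2-dimethyl-5-(prop-2-en-1-yloxy)-10-propyl-2,3,9,10-tetrahydro-4H,8H-pyrano[2,3-f]chromene-4,8-dione
Conditions: K2CO3, DMF, 60 °C
Reagents that add atoms: none
Why: Williamson O-allylation of the hydrogen-bonded phenol under forcing but non-nucleophilic conditions should give the allyl aryl ether.

Step 7
Reactants: 11 (10R)-2,2-dimethyl-5-(prop-2-en-1-yloxy)-10-propyl-2,3,9,10-tetrahydro-4H,8H-pyrano[2,3-f]chromene-4,8-dione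
Product: 12 (10R)-5-hydroxy-2,2-dimethyl-6-(prop-2-en-1-yl)-10-propyl-2,3,9,10-tetrahydro-4H,8H-pyrano[2,3-f]chromene-4,8-dione
Conditions: PhNEt2, 190 °C
Reagents that add atoms: none
Why: aromatic Claisen rearrangement, in which the [3,3] shift can deliver the allyl group only to C6 (the one unsubstituted ortho position) and tautomerisation regenerates the phenol.

Step 8
Reactants: 12 (10R)-5-hydroxy-2,2-dimethyl-6-(prop-2-en-1-yl)-10-propyl-2,3,9,10-tetrahydro-4H,8H-pyrano[2,3-f]chromene-4,8-dione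
Product: 13 (10R)-5-[(tert-butyldimethylsilyl)oxy]-2,2-dimethyl-6-(prop-2-en-1-yl)-10-propyl-2,3,9,10-tetrahydro-4H,8H-pyrano[2,3-f]chromene-4,8-dione
Conditions: TBSOTf, 2,6-lutidine, CH2Cl2, 0 °C
Reagents that add atoms: tert-butyldimethylsilyl trifluoromethanesulfonate, CC(C)(C)[Si](C)(C)OS(=O)(=O)C(F)(F)F
Why: silylation of the hindered, chelated phenol with the silyl triflate should mask the oxygen nucleophile that would otherwise cyclise onto the π-allyl intermediate of step 10.

Step 9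
Reactants: 13 (10R)-5-[(tert-butyldimethylsilyl)oxy]-2,2-dimethyl-6-(prop-2-en-1-yl)-10-propyl-2,3,9,10-tetrahydro-4H,8H-pyrano[2,3-f]chromene-4,8-dione; 14 tert-butyl prop-2-en-1-yl carbonate
Product: 15 tert-butyl (2E)-4-[(10R)-5-[(tert-butyldimethylsilyl)oxy]-2,2-dimethyl-4,8-dioxo-10-propyl-2,3,9,10-tetrahydro-4H,8H-pyrano[2,3-f]chromen-6-yl]but-2-en-1-yl carbonate
Conditions: Hoveyda–Grubbs II (5 mol %), 14 in excess, CH2Cl2, 40 °C
Reagents that add atoms: none
Why: olefin cross-metathesis of the terminal allyl group with an excess of the allyl carbonate should give the internal allylic carbonate, mainly as the E isomer, with loss of ethene.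

Step 10
Reactants: 15 tert-butyl (2E)-4-[(10R)-5-[(tert-butyldimethylsilyl)oxy]-2,2-dimethyl-4,8-dioxo-10-propyl-2,3,9,10-tetrahydro-4H,8H-pyrano[2,3-f]chromen-6-yl]but-2-en-1-yl carbonate; 16 4,4,5,5-tetramethyl-2-(2-methylprop-2-en-1-yl)-1,3,2-dioxaborolane
Product: 17 (10R)-5-[(tert-butyldimethylsilyl)oxy]-6-[(2S)-2-ethenyl-4-methylpent-4-en-1-yl]-2,2-dimethyl-10-propyl-2,3,9,10-tetrahydro-4H,8H-pyrano[2,3-f]chromene-4,8-dione
Conditions: Pd2(dba)3 (2.5 mol %), (S)-MeO-furyl-BIPHEP (5 mol %), THF, rt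
Reagents that add atoms: none
Why: Pd-catalysed enantioselective allyl–allyl cross-coupling (Morken type), in which 3,3′-reductive elimination from the bis(η1-allyl)palladium complex forms the branched 1,5-diene and the chiral bisphosphine should set the (S) centre that becomes C1 of the cyclobutane.

Step 11
Reactants: 17 (10R)-5-[(tert-butyldimethylsilyl)oxy]-6-[(2S)-2-ethenyl-4-methylpent-4-en-1-yl]-2,2-dimethyl-10-propyl-2,3,9,10-tetrahydro-4H,8H-pyrano[2,3-f]chromene-4,8-dione
Product: 18 (10R)-5-[(tert-butyldimethylsilyl)oxy]-6-[(2R)-4-chloro-2-ethenyl-4-methylpentyl]-2,2-dimethyl-10-propyl-2,3,9,10-tetrahydro-4H,8H-pyrano[2,3-f]chromene-4,8-dione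
Conditions: anhydrous HCl, CH2Cl2, −20 to 0 °C
Reagents that add atoms: hydrogen chloride, Cl
Why: Markovnikov hydrochlorination, in which the 1,1-disubstituted alkene is protonated to a tertiary cation far faster than the vinyl group, so HCl should add only there (the descriptor changes by CIP priority only).

Step 12
Reactants: 18 (10R)-5-[(tert-butyldimethylsilyl)oxy]-6-[(2R)-4-chloro-2-ethenyl-4-methylpentyl]-2,2-dimethyl-10-propyl-2,3,9,10-tetrahydro-4H,8H-pyrano[2,3-f]chromene-4,8-dione; 19 trimethyl(2-methylprop-2-en-1-yl)silane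
Product: 20 (10R)-5-[(tert-butyldimethylsilyl)oxy]-6-[(2R,3E)-2-(2-chloro-2-methylpropyl)-4-methyl-5-(trimethylsilyl)pent-3-en-1-yl]-2,2-dimethyl-10-propyl-2,3,9,10-tetrahydro-4H,8H-pyrano[2,3-f]chromene-4,8-dione
Conditions: Hoveyda–Grubbs II (10 mol %), 19 in excess, CH2Cl2, 40 °C
Reagents that add atoms: none
Why: olefin cross-metathesis of the remaining vinyl group with an excess of the 1,1-disubstituted allylsilane should give the trisubstituted allylsilane, mainly E, the tertiary chloride being inert to the ruthenium carbene.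

Step 13
Reactants: 20 (10R)-5-[(tert-butyldimethylsilyl)oxy]-6-[(2R,3E)-2-(2-chloro-2-methylpropyl)-4-methyl-5-(trimethylsilyl)pent-3-en-1-yl]-2,2-dimethyl-10-propyl-2,3,9,10-tetrahydro-4H,8H-pyrano[2,3-f]chromene-4,8-dione
Product: 21 (10R)-5-[(tert-butyldimethylsilyl)oxy]-6-{[(1S,2R)-3,3-dimethyl-2-(prop-1-en-2-yl)cyclobutyl]methyl}-2,2-dimethyl-10-propyl-2,3,9,10-tetrahydro-4H,8H-pyrano[2,3-f]chromene-4,8-dione
Conditions: TiCl4 (3 equiv), CH2Cl2, −78 °C; cold quench with Et3N, then aq. NaHCO3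
Reagents that add atoms: none
Why: Proposed new method: TiCl4 ionises the tertiary chloride to a tertiary carbocation at the future C3, which is attacked by the γ-carbon of the tethered allylsilane to give a β-silyl cation that loses Me3SiCl at once and leaves the isopropenyl group; the closest known reactions are the Hosomi–Sakurai/Reetz allylation of tertiary alkyl chlorides (intermolecular) and intramolecular allylsilane–cation cyclisations to five- and six-membered rings. The four-membered ring closes in a 4-exo-trig (SE2′) mode by forming C2–C3. The new stereocentre C2 is controlled by the existing C1 centre, because in the puckered transition state the arylmethyl group on C1 and the silylated propenyl arm on C2 should sit trans, which gives the (1S,2R) ring. The step needs ring closure to beat elimination, protodesilylation and ring expansion: elimination of the cation is reversible under HCl/TiCl4 whereas loss of silicon is not, a tertiary cation and a trisubstituted allylsilane react near diffusion control on the Mayr scales, and desilylation of the β-silyl cation should outrun its cyclobutylcarbinyl-to-cyclopentyl shift. No other cyclisation mode leads to a stabilised cation (the α-carbon bears silicon, and 5-endo attack would give a secondary cation), and every aromatic position is substituted, so no Friedel–Crafts path competes.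

Step 14
Reactants: 21 (10R)-5-[(tert-butyldimethylsilyl)oxy]-6-{[(1S,2R)-3,3-dimethyl-2-(prop-1-en-2-yl)cyclobutyl]methyl}-2,2-dimethyl-10-propyl-2,3,9,10-tetrahydro-4H,8H-pyrano[2,3-f]chromene-4,8-dione
Product: 23 methyl (3R)-3-[6-{[(1S,2R)-3,3-dimethyl-2-(prop-1-en-2-yl)cyclobutyl]methyl}-5,7-dihydroxy-2,2-dimethyl-4-oxo-3,4-dihydro-2H-chromen-8-yl]hexanoate, via desilylated phenol lactone 22 (not isolated)
Conditions: K2CO3, MeOH, 0 °C to rt; aq. NH4Cl, used at once
Reagents that add atoms: methanol, CO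
Why: base-mediated methanolysis, in which methoxide should cleave the aryl silyl ether and open the aryl ester (lactone) to the methyl ester, freeing both phenols that flank C6 without touching a stereocentre.

Step 15
Reactants: 23 methyl (3R)-3-[6-{[(1S,2R)-3,3-dimethyl-2-(prop-1-en-2-yl)cyclobutyl]methyl}-5,7-dihydroxy-2,2-dimethyl-4-oxo-3,4-dihydro-2H-chromen-8-yl]hexanoate; 24 3-methylbut-2-en-1-yl acetate
Product: 25 methyl (3R)-3-[(6R)-6-{[(1S,2R)-3,3-dimethyl-2-(prop-1-en-2-yl)cyclobutyl]methyl}-5-hydroxy-2,2-dimethyl-6-(3-methylbut-2-en-1-yl)-4,7-dioxo-3,4,6,7-tetrahydro-2H-chromen-8-yl]hexanoate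
Conditions: Pd2(dba)3 (2.5 mol %), DACH-phenyl Trost ligand (7.5 mol %, the enantiomer that delivers (6R)-25), Cs2CO3, THF, 0 °C
Reagents that add atoms: none
Why: Pd-catalysed asymmetric allylic alkylation (Tsuji–Trost) used as an alkylative dearomatisation, in which the acylphloroglucinol anion attacks the π-prenyl palladium complex through C6 at the unsubstituted allyl terminus (O-allylation being reversible, C8 being hindered by its secondary alkyl group) and the Trost ligand should select the face that gives the 6R quaternary centre.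

Step 16
Reactants: 25 methyl (3R)-3-[(6R)-6-{[(1S,2R)-3,3-dimethyl-2-(prop-1-en-2-yl)cyclobutyl]methyl}-5-hydroxy-2,2-dimethyl-6-(3-methylbut-2-en-1-yl)-4,7-dioxo-3,4,6,7-tetrahydro-2H-chromen-8-yl]hexanoate
Product: 26 (3R)-3-[(6R)-6-{[(1S,2R)-3,3-dimethyl-2-(prop-1-en-2-yl)cyclobutyl]methyl}-5-hydroxy-2,2-dimethyl-6-(3-methylbut-2-en-1-yl)-4,7-dioxo-3,4,6,7-tetrahydro-2H-chromen-8-yl]hexanoic acid
Conditions: LiOH, THF/H2O, 0 °C to rt; then 1 M HCl to pH 3–4 at 0 °C
Reagents that add atoms: lithium hydroxide, [Li+].[OH-]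
Why: saponification of the methyl ester followed by careful acidification should give the acid, no stereocentre being enolisable under these conditions.

## Compound list

1 | phloroglucinol | Oc1cc(O)cc(O)c1 | starting material
2 | ethyl 3-oxohexanoate | CCCC(=O)CC(=O)OCC | starting material
3 | 5,7-dihydroxy-4-propyl-2H-chromen-2-one | CCCC1=CC(=O)Oc2cc(O)cc(O)c12 | intermediate
4 | 5-hydroxy-7-methoxy-4-propyl-2H-chromen-2-one | CCCC1=CC(=O)Oc2cc(OC)cc(O)c12 | intermediate
5 | (4R)-5-hydroxy-7-methoxy-4-propyl-3,4-dihydro-2H-chromen-2-one | CCC[C@@H]1CC(=O)Oc2cc(OC)cc(O)c12 | intermediate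
6 | 3-methylbut-2-enoic acid | CC(C)=CC(=O)O | starting material
7 | (4R)-5-hydroxy-7-methoxy-6-(3-methylbut-2-enoyl)-4-propyl-3,4-dihydro-2H-chromen-2-one (not isolated) | CCC[C@@H]1CC(=O)Oc2cc(OC)c(C(=O)C=C(C)C)c(O)c12 | intermediate
8 | (10R)-5-methoxy-2,2-dimethyl-10-propyl-2,3,9,10-tetrahydro-4H,8H-pyrano[2,3-f]chromene-4,8-dione | CCC[C@@H]1CC(=O)Oc2cc(OC)c3C(=O)CC(C)(C)Oc3c12 | intermediate
9 | (10R)-5-hydroxy-2,2-dimethyl-10-propyl-2,3,9,10-tetrahydro-4H,8H-pyrano[2,3-f]chromene-4,8-dione | CCC[C@@H]1CC(=O)Oc2cc(O)c3C(=O)CC(C)(C)Oc3c12 | intermediate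
10 | allyl bromide (3-bromoprop-1-ene) | C=CCBr | starting material
11 | (10R)-2,2-dimethyl-5-(prop-2-en-1-yloxy)-10-propyl-2,3,9,10-tetrahydro-4H,8H-pyrano[2,3-f]chromene-4,8-dione | CCC[C@@H]1CC(=O)Oc2cc(OCC=C)c3C(=O)CC(C)(C)Oc3c12 | intermediate
12 | (10R)-5-hydroxy-2,2-dimethyl-6-(prop-2-en-1-yl)-10-propyl-2,3,9,10-tetrahydro-4H,8H-pyrano[2,3-f]chromene-4,8-dione | CCC[C@@H]1CC(=O)Oc2c(CC=C)c(O)c3C(=O)CC(C)(C)Oc3c12 | intermediate
13 | (10R)-5-[(tert-butyldimethylsilyl)oxy]-2,2-dimethyl-6-(prop-2-en-1-yl)-10-propyl-2,3,9,10-tetrahydro-4H,8H-pyrano[2,3-f]chromene-4,8-dione | CCC[C@@H]1CC(=O)Oc2c(CC=C)c(O[Si](C)(C)C(C)(C)C)c3C(=O)CC(C)(C)Oc3c12 | intermediate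
14 | tert-butyl prop-2-en-1-yl carbonate | C=CCOC(=O)OC(C)(C)C | starting material
15 | tert-butyl (2E)-4-[(10R)-5-[(tert-butyldimethylsilyl)oxy]-2,2-dimethyl-4,8-dioxo-10-propyl-2,3,9,10-tetrahydro-4H,8H-pyrano[2,3-f]chromen-6-yl]but-2-en-1-yl carbonate | CCC[C@@H]1CC(=O)Oc2c(C/C=C/COC(=O)OC(C)(C)C)c(O[Si](C)(C)C(C)(C)C)c3C(=O)CC(C)(C)Oc3c12 | intermediate
16 | 4,4,5,5-tetramethyl-2-(2-methylprop-2-en-1-yl)-1,3,2-dioxaborolane | CC(=C)CB1OC(C)(C)C(C)(C)O1 | starting material
17 | (10R)-5-[(tert-butyldimethylsilyl)oxy]-6-[(2S)-2-ethenyl-4-methylpent-4-en-1-yl]-2,2-dimethyl-10-propyl-2,3,9,10-tetrahydro-4H,8H-pyrano[2,3-f]chromene-4,8-dione | CCC[C@@H]1CC(=O)Oc2c(C[C@H](CC(C)=C)C=C)c(O[Si](C)(C)C(C)(C)C)c3C(=O)CC(C)(C)Oc3c12 | intermediate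
18 | (10R)-5-[(tert-butyldimethylsilyl)oxy]-6-[(2R)-4-chloro-2-ethenyl-4-methylpentyl]-2,2-dimethyl-10-propyl-2,3,9,10-tetrahydro-4H,8H-pyrano[2,3-f]chromene-4,8-dione | CCC[C@@H]1CC(=O)Oc2c(C[C@H](CC(C)(C)Cl)C=C)c(O[Si](C)(C)C(C)(C)C)c3C(=O)CC(C)(C)Oc3c12 | intermediate
19 | trimethyl(2-methylprop-2-en-1-yl)silane | CC(=C)C[Si](C)(C)C | starting material
20 | (10R)-5-[(tert-butyldimethylsilyl)oxy]-6-[(2R,3E)-2-(2-chloro-2-methylpropyl)-4-methyl-5-(trimethylsilyl)pent-3-en-1-yl]-2,2-dimethyl-10-propyl-2,3,9,10-tetrahydro-4H,8H-pyrano[2,3-f]chromene-4,8-dione | CCC[C@@H]1CC(=O)Oc2c(C[C@H](CC(C)(C)Cl)/C=C(\C)C[Si](C)(C)C)c(O[Si](C)(C)C(C)(C)C)c3C(=O)CC(C)(C)Oc3c12 | intermediate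
21 | (10R)-5-[(tert-butyldimethylsilyl)oxy]-6-{[(1S,2R)-3,3-dimethyl-2-(prop-1-en-2-yl)cyclobutyl]methyl}-2,2-dimethyl-10-propyl-2,3,9,10-tetrahydro-4H,8H-pyrano[2,3-f]chromene-4,8-dione | CCC[C@@H]1CC(=O)Oc2c(C[C@@H]4CC(C)(C)[C@H]4C(C)=C)c(O[Si](C)(C)C(C)(C)C)c3C(=O)CC(C)(C)Oc3c12 | intermediate
22 | (10R)-6-{[(1S,2R)-3,3-dimethyl-2-(prop-1-en-2-yl)cyclobutyl]methyl}-5-hydroxy-2,2-dimethyl-10-propyl-2,3,9,10-tetrahydro-4H,8H-pyrano[2,3-f]chromene-4,8-dione (not isolated) | CCC[C@@H]1CC(=O)Oc2c(C[C@@H]4CC(C)(C)[C@H]4C(C)=C)c(O)c3C(=O)CC(C)(C)Oc3c12 | intermediate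
23 | methyl (3R)-3-[6-{[(1S,2R)-3,3-dimethyl-2-(prop-1-en-2-yl)cyclobutyl]methyl}-5,7-dihydroxy-2,2-dimethyl-4-oxo-3,4-dihydro-2H-chromen-8-yl]hexanoate | CCC[C@H](CC(=O)OC)c1c(O)c(C[C@@H]3CC(C)(C)[C@H]3C(C)=C)c(O)c2C(=O)CC(C)(C)Oc12 | intermediate
24 | 3-methylbut-2-en-1-yl acetate (prenyl acetate) | CC(C)=CCOC(C)=O | starting material
25 | methyl (3R)-3-[(6R)-6-{[(1S,2R)-3,3-dimethyl-2-(prop-1-en-2-yl)cyclobutyl]methyl}-5-hydroxy-2,2-dimethyl-6-(3-methylbut-2-en-1-yl)-4,7-dioxo-3,4,6,7-tetrahydro-2H-chromen-8-yl]hexanoate | C=C(C)[C@H]1[C@H](C[C@]2(CC=C(C)C)C(=O)C([C@H](CCC)CC(=O)OC)=C3OC(C)(C)CC(=O)C3=C2O)CC1(C)C | intermediate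
26 | (3R)-3-[(6R)-6-{[(1S,2R)-3,3-dimethyl-2-(prop-1-en-2-yl)cyclobutyl]methyl}-5-hydroxy-2,2-dimethyl-6-(3-methylbut-2-en-1-yl)-4,7-dioxo-3,4,6,7-tetrahydro-2H-chromen-8-yl]hexanoic acid | C=C(C)[C@H]1[C@H](C[C@]2(CC=C(C)C)C(=O)C([C@H](CCC)CC(=O)O)=C3OC(C)(C)CC(=O)C3=C2O)CC1(C)C | target

## Step count and risks

Total step count: 16. Longest linear sequence: 16 steps (1 to 26; all building blocks enter this single line).

**Risk 1, step 13 (proposed new method).** The tertiary cation may be consumed by elimination and the allylsilane by protodesilylation before the strained ring closes, or the cyclobutylcarbinyl cation may ring-expand before silicon leaves. The fallback uses known chemistry and brings the four-membered ring in ready-made; it sets out from 9 and comes back at 21. Iodination of the only free aromatic position of 9 (NIS, MeCN) should give (10R)-5-hydroxy-6-iodo-2,2-dimethyl-10-propyl-2,3,9,10-tetrahydro-4H,8H-pyrano[2,3-f]chromene-4,8-dione F1, and silylation (TBSOTf, 2,6-lutidine) its silyl ether F2. In parallel, EtAlCl2-promoted [2+2] cycloaddition of methyl propiolate with isobutene should give methyl 3,3-dimethylcyclobut-1-ene-1-carboxylate F3. Copper-catalysed conjugate addition of isopropenylmagnesium bromide (CuBr·SMe2, TMSCl), followed by NaOMe equilibration, should give racemic methyl trans-3,3-dimethyl-2-(prop-1-en-2-yl)cyclobutane-1-carboxylate F4. LiAlH4 reduction gives the alcohol F5, I2/PPh3/imidazole the iodide F6, and zinc insertion (Zn, LiCl, THF) the alkylzinc iodide F7. Negishi coupling of F2 with F7 (Pd(OAc)2, SPhos) should give 21 together with its (1R,2S)-cyclobutyl diastereomer F8, which is removed by chromatography.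

**Risk 2, step 12.** Cross-metathesis between the α-branched vinyl group and a 1,1-disubstituted partner may be slow and lose out to homodimerisation or catalyst decay. The fallback sets out from 18 and comes back at 20. Lemieux–Johnson cleavage of the vinyl group (OsO4 cat., NaIO4, 2,6-lutidine, dioxane/H2O) should give the aldehyde F9. Wittig olefination at −78 °C with [1-(trimethylsilyl)propan-2-ylidene]triphenylphosphorane F10 (from ethyltriphenylphosphonium bromide, n-BuLi, ICH2SiMe3, n-BuLi) should give 20 together with its 3Z isomer F11; both isomers are expected to lead to 21 in step 13.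

**Risk 3, step 15.** The catalyst may discriminate the two faces of C6 poorly, or O-prenylation and attack at the tertiary allyl terminus may compete. The fallback sets out from 23 and comes back at 25. Uncatalysed alkylative dearomatisation (prenyl bromide, NaOMe, MeOH, 0 °C), the classical C-prenylation of acylphloroglucinol anions, should give 25 and its C6 epimer F12, which are diastereomers and are separated by preparative HPLC.

Further compounds
F1 | step 13 | (10R)-5-hydroxy-6-iodo-2,2-dimethyl-10-propyl-2,3,9,10-tetrahydro-4H,8H-pyrano[2,3-f]chromene-4,8-dione | CCC[C@@H]1CC(=O)Oc2c(I)c(O)c3C(=O)CC(C)(C)Oc3c12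
F2 | step 13 | (10R)-5-[(tert-butyldimethylsilyl)oxy]-6-iodo-2,2-dimethyl-10-propyl-2,3,9,10-tetrahydro-4H,8H-pyrano[2,3-f]chromene-4,8-dione | CCC[C@@H]1CC(=O)Oc2c(I)c(O[Si](C)(C)C(C)(C)C)c3C(=O)CC(C)(C)Oc3c12
F3 | step 13 | methyl 3,3-dimethylcyclobut-1-ene-1-carboxylate | COC(=O)C1=CC(C)(C)C1
F4 | step 13 | methyl trans-3,3-dimethyl-2-(prop-1-en-2-yl)cyclobutane-1-carboxylate (racemic; the (1R,2R) enantiomer is drawn) | COC(=O)[C@@H]1CC(C)(C)[C@H]1C(C)=C
F5 | step 13 | [trans-3,3-dimethyl-2-(prop-1-en-2-yl)cyclobutyl]methanol (racemic; the (1R,2R) enantiomer is drawn) | OC[C@@H]1CC(C)(C)[C@H]1C(C)=C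
F6 | step 13 | trans-1-(iodomethyl)-3,3-dimethyl-2-(prop-1-en-2-yl)cyclobutane (racemic; the (1R,2R) enantiomer is drawn) | IC[C@@H]1CC(C)(C)[C@H]1C(C)=C
F7 | step 13 | {[trans-3,3-dimethyl-2-(prop-1-en-2-yl)cyclobutyl]methyl}zinc iodide (racemic; the (1R,2R) enantiomer is drawn) | I[Zn]C[C@@H]1CC(C)(C)[C@H]1C(C)=C
F8 | step 13 | (10R)-5-[(tert-butyldimethylsilyl)oxy]-6-{[(1R,2S)-3,3-dimethyl-2-(prop-1-en-2-yl)cyclobutyl]methyl}-2,2-dimethyl-10-propyl-2,3,9,10-tetrahydro-4H,8H-pyrano[2,3-f]chromene-4,8-dione | CCC[C@@H]1CC(=O)Oc2c(C[C@H]4CC(C)(C)[C@@H]4C(C)=C)c(O[Si](C)(C)C(C)(C)C)c3C(=O)CC(C)(C)Oc3c12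
F9 | step 12 | (2R)-2-{[(10R)-5-[(tert-butyldimethylsilyl)oxy]-2,2-dimethyl-4,8-dioxo-10-propyl-2,3,9,10-tetrahydro-4H,8H-pyrano[2,3-f]chromen-6-yl]methyl}-4-chloro-4-methylpentanal | CCC[C@@H]1CC(=O)Oc2c(C[C@H](CC(C)(C)Cl)C=O)c(O[Si](C)(C)C(C)(C)C)c3C(=O)CC(C)(C)Oc3c12
F10 | step 12 | [1-(trimethylsilyl)propan-2-ylidene]triphenylphosphorane | CC(C[Si](C)(C)C)=P(c1ccccc1)(c1ccccc1)c1ccccc1
F11 | step 12 | (10R)-5-[(tert-butyldimethylsilyl)oxy]-6-[(2R,3Z)-2-(2-chloro-2-methylpropyl)-4-methyl-5-(trimethylsilyl)pent-3-en-1-yl]-2,2-dimethyl-10-propyl-2,3,9,10-tetrahydro-4H,8H-pyrano[2,3-f]chromene-4,8-dione | CCC[C@@H]1CC(=O)Oc2c(C[C@H](CC(C)(C)Cl)/C=C(/C)C[Si](C)(C)C)c(O[Si](C)(C)C(C)(C)C)c3C(=O)CC(C)(C)Oc3c12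
F12 | step 15 | methyl (3R)-3-[(6S)-6-{[(1S,2R)-3,3-dimethyl-2-(prop-1-en-2-yl)cyclobutyl]methyl}-5-hydroxy-2,2-dimethyl-6-(3-methylbut-2-en-1-yl)-4,7-dioxo-3,4,6,7-tetrahydro-2H-chromen-8-yl]hexanoate | C=C(C)[C@H]1[C@H](C[C@@]2(CC=C(C)C)C(=O)C([C@H](CCC)CC(=O)OC)=C3OC(C)(C)CC(=O)C3=C2O)CC1(C)C
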